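Read the D of teal as two things, free D and D parked with X as G, and ask what share of it is free, since the row asks for free D.

| setting | green | teal | noon | midnight | winter |
|---|---|---|---|---|---|
| L | 0.022 M | 0.022 M | 0.022 M | 0.022 M | 0.022 M |
| X | 0.70 equiv | 2.9 equiv | 0.500 equiv | 1.00 equiv | 2.00 equiv |
| J | 0.70 equiv | 0.70 equiv | 0.700 equiv | 0.700 equiv | 0.700 equiv |
| remark | run made earlier | run made earlier |  |  |  |
| time |  |  | 12 min | 12 min | 12 min |

- green (time / min: D / %, L / %): 3.00: 17.0, 30.9; 6.00: 24.7, 31.1; 10.0: 27.4, 30.7; 12.0: 28.7, 30.5
- teal (time / min: D / %, L / %): 3.00: 25.8, 0.6; 6.00: 36.8, 0.6; 10.0: 44.5, 0; 12.0: 47.0, 0.2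

(scatter of a reading: 0.3 percentage points)

- for D the G are counted in
- the earlier runs were read with a standard deviation of 0.3 percentage points
- steps under discussion: J + Q <-> D; L + X <-> Z + Q; X + D <-> G; D <-> E
- the concentration of D that is asked is that of its free form alone
- "hardly changes" means that all values lie within two and a half points (for a concentration: within two and a half percent of the largest)

- [D] (only what is free in solution) at the end for noon, midnight, winter, in this order
- the course of these numbers from the first flask to the last (hardly changes / falls, then rises / falls all the way / rises all the way / rises, then falls)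

In green, L stops at 30.5%, which leaves 0.500% of the L charge as X, so we treat green's D as free and take Q equal to J. With amounts as fractions of the L charge, we write the net rate of D as a·J·Q − b·D, where a is the forward constant and b collects the ways out. The green slopes from 3.00 min to 6.00 min and from 10.0 min to 12.0 min give a = 0.188 /min and b = 0.0948 /min.

But teal's late slope, put into the same law, leaves free D at 12.9%, which is an estimate and not a reading, because the scatter of 0.3 percentage points in the two readings passes through the slope and the division by b, and the errors of a and b come on top. The rest of teal's counted D is G, so G per free D per free X comes to 73.6 /M, the parking constant p, a binding constant. Noon and midnight charge no X beyond the L, while winter's whole excess gives p·[X] = 1.62, so we expect free D to rise and then fall.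

The forecast gives 0.0048 M, 0.0069 M and 0.0041 M, course rises, then falls, on the ground that “excess X is pulling D into G”.

The flask gives 0.00495 M, 0.00723 M and 0.00438 M, course rises, then falls.

    J + Q ⇌ D (K = 570 /M, k = 0.138 /M/s)
    L + X ⇌ Z + Q, settled at all times (K = 110)
    X + D ⇌ G, settled at all times (K = 72.0 /M)
    D ⇌ E (K = 0.611, k = 0.00121 /s)

The fall into winter belongs to the parking: with X + D to G taken away, winter's free D is 0.00792 M in place of 0.00438 M, and the course changes. With 38.2% of its X left in winter, p gives 1.24 G per free D, and the flask holds 1.21. At midnight, with 4.95% of its X left, p gives 0.0802 against a simulated 0.0785.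

(The numbers in the tables are simulated with made-up constants; noise was put on by code.)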